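Compound numbers used throughout: 1–20, assigned in the order of the steps below; 20 is the target.

## The problem

Target 20 is an unsymmetrical methylene-bis(acylphloroglucinol): two hexasubstituted benzene rings joined only through one CH2 group between A5 and B1. Ring A carries butanoyl at A1, free hydroxyls at A2, A4 and A6 and a methyl group at A3. Ring B has the same carbon substituents (methyl B3, butanoyl B5, hydroxyls B2 and B6), but its B4 oxygen is a methyl ether. That ether lies between the methyl and the butanoyl group, on the oxygen that reacts last when a butanoyl-methylphloroglucinol is alkylated.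

There is no stereocentre, so nothing can be relayed; the difficulty is purely regiochemical. Exactly one of five phenolic oxygens is methylated, each acyl group must sit on a defined carbon, and the bridge must join two different rings without homodimers. The sensitive elements are the electron-rich polyphenol and the diarylmethane link between two phloroglucinol nuclei. That link is cleaved or scrambled by alkali and by strong Lewis or protic acid, so acylation or harsh deprotection on the assembled bis-arene must be avoided.

The enabling feature is that ring A is a 2-acylbenzene-1,3,5-triol. Its carbons A6, A5, A4, A3, A2 and A1 map onto C1 to C6 of a 3,5,7-trioxodecanoate; the oxygens at A6, A4 and A2 are the ester and ketone oxygens at C1, C3 and C5; the butanoyl carbonyl is C7. The A1–A6 bond is then a Claisen bond between a doubly activated methylene (C6) and an ester (C1). The A3 methyl and the A5 bridge become plain substituents at C4 and C2 of an open chain, so ring B can be carried complete, as a benzyl group.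

## Retrosynthesis

**20 from 19.** The two O–benzyl bonds at B2 and B6 are cut. Benzyl is preferred over methyl or acetal protection because its removal is neutral. A Lewis acid would not distinguish a protecting ether from the B4 methyl ether and would endanger the bridge. Ring A needs no protection, since its three hydroxyls are created in the ring-forming step. The forward reaction must cleave two benzyl ethers without reducing two aryl ketones.

**19 from 17 (through 18).** The A1–A6 bond is cut and ring A is unfolded to triketo ester 17 (C1 = A6, C2 = A5, C3 = A4, C4 = A3, C5 = A2, C6 = A1, C7–C10 = butanoyl). The neighbouring cuts are less attractive within this plan: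
- Opening at C2/C7 (aldol fold) leads to a resorcylate, not a phloroglucinol.
- Cutting the A1–acyl bond places a Friedel–Crafts step on the acid-labile bis-arene.
- Cutting at the bridge returns two nucleophilic phenols that must be cross-coupled.

The precursor has one ring less, and its two epimerizable centres (C2, C4) disappear on aromatization through trione 18. The forward reaction must favour C-acylation by C6 over aldol closure, lactonization and retro-Claisen cleavage.

**17 from 16.** The C7 ketone is masked as a dioxolane. In 16 the C6 methylene is activated by one carbonyl only, so the chain can be assembled with strong base without folding prematurely. The unmasking must be mild enough that the 1,3,5-tricarbonyl array does not cyclodehydrate.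

**16 from 11 and 14.** The C4–C5 bond is cut. C4 is the γ-carbon of β-keto ester 11, the natural nucleophilic site of its polyanion, and C5 is supplied as Weinreb amide 14. This cut divides the chain into two pieces that both descend from commercial β-keto esters (10 and 12). A cut at C5–C6 or C2–C3 would require an acyl donor that is itself a β-keto acid derivative. The amide keeps the new ketone masked as a chelate until work-up, so the acidic 1,3-diketone never meets unreacted carbanion. The forward step must be γ-selective although ring B carries an enolizable ketone. Amide 14 goes back to keto ester 12 through ketal ester 13.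

**11 from 9 and 10.** The C2–CH2 bond is cut. The bridge carbon travels with ring B as the benzylic bromide 9, and C2 of 10 is the only acidic position at this stage, so the regiochemistry is automatic. After chain extension C2 and C4 would compete, which is why this bond is made first. The precursor 10 is a commodity chemical.

**9 from 8, 7 and 5.** The bromide comes from alcohol 8, and this from aldehyde 7. The B1–C bond is then cut by a formylation transform at the single unsubstituted ring carbon of 5. Putting the one-carbon unit on last avoids any regiochemical question on the ring and leaves the labile bromide to the final operation on ring B.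

**5 from 4, 3, 1 and 2.** The O–methyl bond, the two O–benzyl bonds and the B5–acyl bond are cut in this order. Acylation of symmetrical 1 with 2 can give only 3. In 3 the hydroxyl between methyl and carbonyl is the least reactive, so the two benzyl groups go on first (4) and the methyl ether is placed last (5), exactly on the oxygen the target requires.

## Roads not taken

**Alternative 1:** Both aryl–acyl bonds (A1–C(=O) and B5–C(=O)) are cut, leaving the bridged bis-phenol as its pentabutanoate A1.
- *Forward step:* a Lewis acid promotes a twofold Fries rearrangement that moves one butanoyl group to the single free carbon of each ring and gives tributanoate A2. The three remaining esters are then cleaved.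
- *Merits:* two C–C bonds form in one operation, C-regiochemistry is automatic, and the route would be much shorter than the chosen one.
- *Weak points:* Fries conditions are those under which diarylmethanes of phloroglucinols undergo ipso-protonation and bridge scission. The B4 methyl ether ends up ortho to a new ketone, the arrangement most prone to Lewis-acid demethylation. A2 is one of several positional isomers and needs a deacylation that 20 tolerates poorly. The unsymmetrical core behind A1 must be made from two different rings that each have two free positions, which invites oligomers and homodimers.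
- *Comparison:* on step count this road is clearly better. The chosen plan is longer, but it never exposes a formed bis-arene to Lewis acid, places each acyl group by construction, and ends with a neutral step.

**Alternative 2:** The B1–B6 bond of ring B is cut and ring B is derived from the 4-methoxy-2-pyranone A3.
- *Forward step:* an alkoxide opens the lactone of A3, and the ketone α-carbon that carries ring A as a benzyl group closes onto the new ester, giving A4.
- *Merits:* the B4 ether comes from the pyranone methoxy group, so its position is beyond doubt. In this respect the road is better than the chosen plan, whose ether position rests on the reactivity order of three hydroxyls (steps 2 and 3).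
- *Weak points:* the nucleophile is a singly activated α-methylene, against the doubly activated C6 of 17, so closure needs harsher base and competes with re-lactonization. A4 lacks the B5 butanoyl group, which must then be added with 2 and a Lewis acid to a substrate with two free phenols, three benzyl ethers and the bridge in place. Building A3 also needs strong base next to the ring A ketone.
- *Comparison:* the chosen plan has an extra risk in placing the ether, but it carries both butanoyl groups from the start and needs no late acylation.

**Alternative 3:** The bonds B2–B3, B4–B5 and B1–B2 are cut; ring B is made from cyclobutenone A5 and 1-methoxypropyne A6.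
- *Forward step:* heating opens A5 to a vinylketene, which adds A6; the new cyclobutenone opens and closes by 6π electrocyclization to phenol A7.
- *Merits:* neutral thermal conditions; the ether position is set by the polarity of A6; B2 (free) and B6 (benzyl) are differentiated at once. The regiochemical certainty for ring B is higher than in the chosen plan.
- *Weak points:* A5, a 4-alkylated 3-alkoxycyclobutenone carrying all of ring A, is not a commodity and its preparation again involves enolate chemistry beside an aryl ketone. A6 is volatile and sensitive. A7 lacks the B5 butanoyl group, so the same late Friedel–Crafts problem as in Alternative 2 returns.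
- *Comparison:* the chosen plan offers commodity building blocks, ordinary enolate chemistry and no C–C bond formation on the assembled bis-arene.

Key step: step 12

Remark on the chemistry: intermediates 11, 15, 16, 17 and 18 have epimerizable centres and exist as keto–enol mixtures. They are carried as mixtures and drawn without configuration, since these centres all become sp2 carbons of ring A. Adduct 15 exists as a lithium chelate and is drawn O-protonated.

## Route

Step 1
Reactants: 1 2,4,6-trihydroxytoluene; 2 butyryl chloride
Product: 3 1-(2,4,6-trihydroxy-3-methylphenyl)butan-1-one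
Conditions: AlCl3, PhNO2/CH2Cl2, 0 °C → rt; aq. HCl
Reagents that add atoms: none
Why: Friedel–Crafts C-acylation of a phloroglucinol; the two free ring positions of 1 are equivalent, so one product is possible, and the first acyl group deactivates the ring toward a second.

Step 2
Reactants: 3 1-(2,4,6-trihydroxy-3-methylphenyl)butan-1-one
Product: 4 1-[4,6-bis(benzyloxy)-2-hydroxy-3-methylphenyl]butan-1-one
Conditions: BnBr (2.05 equiv), K2CO3, acetone, reflux
Reagents that add atoms: benzyl bromide, BrCc1ccccc1
Why: Williamson etherification; the non-chelated 4-OH (para to C=O) and the less hindered 6-OH should react, while the 2-OH, held in a buttressed hydrogen bond between methyl and carbonyl, should stay free. This is the pattern known for partial alkylation of C-methylated phloracylphenones.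

Step 3
Reactants: 4 1-[4,6-bis(benzyloxy)-2-hydroxy-3-methylphenyl]butan-1-one
Product: 5 1-[4,6-bis(benzyloxy)-2-methoxy-3-methylphenyl]butan-1-one
Conditions: MeI, K2CO3, DMF, 50 °C
Reagents that add atoms: iodomethane, CI
Why: Williamson methylation of the remaining chelated phenol under more forcing conditions; K2CO3 is too weak to enolize the ketone, so only oxygen is methylated.

Step 4
Reactants: 5 1-[4,6-bis(benzyloxy)-2-methoxy-3-methylphenyl]butan-1-one
Product: 7 2,6-bis(benzyloxy)-3-butanoyl-4-methoxy-5-methylbenzaldehyde, via aryl iminium chloride 6 (not isolated)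
Conditions: POCl3, DMF, 0 → 60 °C; then H2O
Reagents that add atoms: N,N-dimethylformamide, CN(C)C=O; water, O
Why: Vilsmeier–Haack formylation at the only free ring carbon, which is ortho to both benzyloxy groups and para to the methoxy group; the di-ortho-substituted ketone is twisted out of conjugation and deactivates the ring little. Benzyl ethers are stable to the chloroiminium reagent, and iminium salt 6 is hydrolysed on work-up.

Step 5
Reactants: 7 2,6-bis(benzyloxy)-3-butanoyl-4-methoxy-5-methylbenzaldehyde
Product: 8 1-[4,6-bis(benzyloxy)-5-(hydroxymethyl)-2-methoxy-3-methylphenyl]butan-1-one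
Conditions: NaBH4, MeOH/THF, 0 °C
Reagents that add atoms: none
Why: Chemoselective borohydride reduction; the aldehyde should be reduced much faster than the twisted, di-ortho-substituted aryl ketone at 0 °C.

Step 6
Reactants: 8 1-[4,6-bis(benzyloxy)-5-(hydroxymethyl)-2-methoxy-3-methylphenyl]butan-1-one
Product: 9 1-[4,6-bis(benzyloxy)-5-(bromomethyl)-2-methoxy-3-methylphenyl]butan-1-one
Conditions: PBr3, Et2O, 0 °C; used crude
Reagents that add atoms: phosphorus tribromide, BrP(Br)Br
Why: Standard conversion of an activated benzylic alcohol into the bromide; the ring is fully substituted, so the usual self-alkylation of electron-rich benzyl halides is blocked. The bromide is used at once.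

Step 7
Reactants: 9 1-[4,6-bis(benzyloxy)-5-(bromomethyl)-2-methoxy-3-methylphenyl]butan-1-one; 10 methyl 3-oxopentanoate
Product: 11 methyl 2-{[2,6-bis(benzyloxy)-3-butanoyl-4-methoxy-5-methylphenyl]methyl}-3-oxopentanoate (racemic)
Conditions: 10 (2 equiv), NaH, THF, 0 °C; then 9, 0 °C → rt
Reagents that add atoms: none
Why: Acetoacetic-ester-type C-alkylation of the sodium enolate of 10 at C2, its only acidic position; excess of the cheap keto ester suppresses dialkylation, and the preformed enolate leaves no free hydride for the ring B ketone. The new C2 centre is racemic and is destroyed in step 12.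

Step 8
Reactants: 12 ethyl 3-oxohexanoate
Product: 13 ethyl 2-(2-propyl-1,3-dioxolan-2-yl)acetate
Conditions: HOCH2CH2OH, TsOH (cat.), toluene, reflux, Dean–Stark
Reagents that add atoms: ethane-1,2-diol, OCCO
Why: Acid-catalysed ketalization of the ketone of a β-keto ester with azeotropic removal of water.

Step 9
Reactants: 13 ethyl 2-(2-propyl-1,3-dioxolan-2-yl)acetate
Product: 14 N-methoxy-N-methyl-2-(2-propyl-1,3-dioxolan-2-yl)acetamide
Conditions: MeNH(OMe)·HCl, iPrMgCl, THF, −20 → 0 °C
Reagents that add atoms: N,O-dimethylhydroxylamine hydrochloride, CNOC.Cl
Why: Direct ester-to-Weinreb-amide conversion through the chloromagnesium amide, which adds to the ester faster than it is enolized.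

Step 10
Reactants: 11 methyl 2-{[2,6-bis(benzyloxy)-3-butanoyl-4-methoxy-5-methylphenyl]methyl}-3-oxopentanoate; 14 N-methoxy-N-methyl-2-(2-propyl-1,3-dioxolan-2-yl)acetamide
Product: 16 methyl 2-{[2,6-bis(benzyloxy)-3-butanoyl-4-methoxy-5-methylphenyl]methyl}-4-methyl-3,5-dioxo-6-(2-propyl-1,3-dioxolan-2-yl)hexanoate, via chelated carbinolamine adduct 15 (not isolated)
Conditions: LiN(iPr)2 (LDA, 3.1 equiv), THF, −78 → −20 °C; 14 (1.0 equiv), −78 → −20 °C; aq. NH4Cl
Reagents that add atoms: none
Why: Huckin–Weiler γ-acylation of a β-keto ester polyanion with a Weinreb amide. Three equivalents of base deprotonate C2, park the ring B ketone as its less nucleophilic lithium enolate, and then generate the last-formed, most reactive carbanion at C4, which attacks the limiting amide. Adduct 15 survives as a chelate until the quench, so no acidic diketone is present beside unreacted carbanion; the new C4 centre is unassigned and is destroyed later.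

Step 11
Reactants: 16 methyl 2-{[2,6-bis(benzyloxy)-3-butanoyl-4-methoxy-5-methylphenyl]methyl}-4-methyl-3,5-dioxo-6-(2-propyl-1,3-dioxolan-2-yl)hexanoate
Product: 17 methyl 2-{[2,6-bis(benzyloxy)-3-butanoyl-4-methoxy-5-methylphenyl]methyl}-4-methyl-3,5,7-trioxodecanoate
Conditions: 1 M aq. HCl, THF, rt
Reagents that add atoms: water, O
Why: Acid-catalysed hydrolysis of the dioxolane; dilute acid at room temperature is chosen because strong acid or heat would cyclodehydrate the 1,3,5-tricarbonyl array. Benzyl ethers and the methyl ester are stable under these conditions.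

Step 12
Reactants: 17 methyl 2-{[2,6-bis(benzyloxy)-3-butanoyl-4-methoxy-5-methylphenyl]methyl}-4-methyl-3,5,7-trioxodecanoate
Product: 19 1-(3-{[2,6-bis(benzyloxy)-3-butanoyl-4-methoxy-5-methylphenyl]methyl}-2,4,6-trihydroxy-5-methylphenyl)butan-1-one, via 2-acylcyclohexane-1,3,5-trione 18 (not isolated)
Conditions: Mg(OMe)2, MeOH, rt → 50 °C; then cold dil. HCl
Reagents that add atoms: none
Why: Mg(OMe)2 converts 17 into a magnesium polyenolate in which C6, the only CH2 flanked by two ketones and hence the most acidic site, is deprotonated and the ester is held close by chelation of magnesium between the C3 and C1 oxygens. The C6 carbanion adds to the ester carbonyl C1 and methoxide is lost (intramolecular Claisen, Dieckmann-type C-acylation); this forms the A1–A6 bond and gives trione 18, which tautomerizes to phloroglucinol 19. Aromatization and formation of the magnesium phenoxide make the closure irreversible. The closest known reaction type is the base-mediated Claisen cyclization of 3,5,7-trioxoalkanoate esters to 2-acylphloroglucinols, the laboratory counterpart of polyketide folding. Ring A closes in the 6-exo-trig mode (6-enolexo when the C7 enolate is the nucleophile), the carbonyl π bond lying outside the new ring. No stereocentre is formed; the epimerizable centres C2 and C4 of 17 become the sp2 carbons A5 and A3. The step needs C-acylation by C6 to win over aldol closure, O-acylation and retro-Claisen cleavage: the aldol nucleophile C2 is a tertiary, less acidic carbon whose adduct with C7 would hold a quaternary centre and could not aromatize, the propyl α-carbon C8 is activated by one carbonyl only, and with the ketones tied up as enolates the ester is the only electrophilic carbonyl left. Ring B is a spectator, its benzyl ethers, methyl ether and hindered ketone being inert to Mg(OMe)2 in methanol.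

Step 13
Reactants: 19 1-(3-{[2,6-bis(benzyloxy)-3-butanoyl-4-methoxy-5-methylphenyl]methyl}-2,4,6-trihydroxy-5-methylphenyl)butan-1-one
Product: 20 1-{3-[(3-butanoyl-2,6-dihydroxy-4-methoxy-5-methylphenyl)methyl]-2,4,6-trihydroxy-5-methylphenyl}butan-1-one
Conditions: H2 (1 atm), Pd/C, EtOAc, rt
Reagents that add atoms: none
Why: Hydrogenolysis of two benzyl aryl ethers over palladium on carbon; the conditions are neutral, so the bridge and the B4 methyl ether are untouched, and the strongly hydrogen-bonded aryl ketones of acylphloroglucinols are not expected to be reduced at room temperature and atmospheric pressure.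

## Compound list

1 | 2,4,6-trihydroxytoluene (2-methylbenzene-1,3,5-triol) | Cc1c(O)cc(O)cc1O | starting material
2 | butyryl chloride | CCCC(=O)Cl | starting material
3 | 1-(2,4,6-trihydroxy-3-methylphenyl)butan-1-one | CCCC(=O)c1c(O)c(C)c(O)cc1O | intermediate
4 | 1-[4,6-bis(benzyloxy)-2-hydroxy-3-methylphenyl]butan-1-one | CCCC(=O)c1c(O)c(C)c(OCc2ccccc2)cc1OCc1ccccc1 | intermediate
5 | 1-[4,6-bis(benzyloxy)-2-methoxy-3-methylphenyl]butan-1-one | CCCC(=O)c1c(OC)c(C)c(OCc2ccccc2)cc1OCc1ccccc1 | intermediate
6 | aryl iminium chloride, not isolated: {[2,6-bis(benzyloxy)-3-butanoyl-4-methoxy-5-methylphenyl]methylidene}dimethylammonium chloride | CCCC(=O)c1c(OC)c(C)c(OCc2ccccc2)c(C=[N+](C)C)c1OCc1ccccc1.[Cl-] | intermediate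
7 | 2,6-bis(benzyloxy)-3-butanoyl-4-methoxy-5-methylbenzaldehyde | CCCC(=O)c1c(OC)c(C)c(OCc2ccccc2)c(C=O)c1OCc1ccccc1 | intermediate
8 | 1-[4,6-bis(benzyloxy)-5-(hydroxymethyl)-2-methoxy-3-methylphenyl]butan-1-one | CCCC(=O)c1c(OC)c(C)c(OCc2ccccc2)c(CO)c1OCc1ccccc1 | intermediate
9 | 1-[4,6-bis(benzyloxy)-5-(bromomethyl)-2-methoxy-3-methylphenyl]butan-1-one | CCCC(=O)c1c(OC)c(C)c(OCc2ccccc2)c(CBr)c1OCc1ccccc1 | intermediate
10 | methyl 3-oxopentanoate | CCC(=O)CC(=O)OC | starting material
11 | methyl 2-{[2,6-bis(benzyloxy)-3-butanoyl-4-methoxy-5-methylphenyl]methyl}-3-oxopentanoate (racemic) | CCC(=O)C(Cc1c(OCc2ccccc2)c(C)c(OC)c(C(=O)CCC)c1OCc1ccccc1)C(=O)OC | intermediate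
12 | ethyl 3-oxohexanoate | CCCC(=O)CC(=O)OCC | starting material
13 | ethyl 2-(2-propyl-1,3-dioxolan-2-yl)acetate | CCCC1(CC(=O)OCC)OCCO1 | intermediate
14 | N-methoxy-N-methyl-2-(2-propyl-1,3-dioxolan-2-yl)acetamide | CCCC1(CC(=O)N(C)OC)OCCO1 | intermediate
15 | chelated carbinolamine adduct, not isolated, drawn O-protonated: methyl 2-{[2,6-bis(benzyloxy)-3-butanoyl-4-methoxy-5-methylphenyl]methyl}-5-hydroxy-5-[methoxy(methyl)amino]-4-methyl-3-oxo-6-(2-propyl-1,3-dioxolan-2-yl)hexanoate (configuration unassigned) | CCCC1(CC(O)(N(C)OC)C(C)C(=O)C(Cc2c(OCc3ccccc3)c(C)c(OC)c(C(=O)CCC)c2OCc2ccccc2)C(=O)OC)OCCO1 | intermediate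
16 | methyl 2-{[2,6-bis(benzyloxy)-3-butanoyl-4-methoxy-5-methylphenyl]methyl}-4-methyl-3,5-dioxo-6-(2-propyl-1,3-dioxolan-2-yl)hexanoate (configuration unassigned) | CCCC1(CC(=O)C(C)C(=O)C(Cc2c(OCc3ccccc3)c(C)c(OC)c(C(=O)CCC)c2OCc2ccccc2)C(=O)OC)OCCO1 | intermediate
17 | methyl 2-{[2,6-bis(benzyloxy)-3-butanoyl-4-methoxy-5-methylphenyl]methyl}-4-methyl-3,5,7-trioxodecanoate (configuration unassigned) | CCCC(=O)CC(=O)C(C)C(=O)C(Cc1c(OCc2ccccc2)c(C)c(OC)c(C(=O)CCC)c1OCc1ccccc1)C(=O)OC | intermediate
18 | trione, not isolated: 2-butanoyl-4-{[2,6-bis(benzyloxy)-3-butanoyl-4-methoxy-5-methylphenyl]methyl}-6-methylcyclohexane-1,3,5-trione (configuration unassigned) | CCCC(=O)C1C(=O)C(C)C(=O)C(Cc2c(OCc3ccccc3)c(C)c(OC)c(C(=O)CCC)c2OCc2ccccc2)C1=O | intermediate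
19 | 1-(3-{[2,6-bis(benzyloxy)-3-butanoyl-4-methoxy-5-methylphenyl]methyl}-2,4,6-trihydroxy-5-methylphenyl)butan-1-one | CCCC(=O)c1c(O)c(C)c(O)c(Cc2c(OCc3ccccc3)c(C)c(OC)c(C(=O)CCC)c2OCc2ccccc2)c1O | intermediate
20 | 1-{3-[(3-butanoyl-2,6-dihydroxy-4-methoxy-5-methylphenyl)methyl]-2,4,6-trihydroxy-5-methylphenyl}butan-1-one (achiral) | CCCC(=O)c1c(O)c(C)c(O)c(Cc2c(O)c(C)c(OC)c(C(=O)CCC)c2O)c1O | target

## Step count and least certain steps

Total step count: 13. Longest linear sequence: 11 steps (steps 1–7 and 10–13); steps 8 and 9 form the side branch.

**Step 12 (key step).** The most likely failure is diversion of the polyenolate: attack of the C5 enolate oxygen on the ester (lactonization to a 4-hydroxy-2-pyranone), or cleavage of the 1,3-diketone units by methoxide (retro-Claisen) faster than ring closure, because the substituents at C2 and C4 slow the folding of the chain. The fallback gives up the ring synthesis and joins two finished arenes. It sets out from bromide 9 and acylphloroglucinol 3. The sodium phenoxide of 3 (NaOMe, MeOH, 0 °C) should be C-benzylated by 9 at its only unsubstituted ring carbon, which gives 19 directly and returns to the route at 19. No new compound is made.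

**Step 10.** The risk is reaction at the wrong anion: the lithium enolate of the ring B butanoyl group may compete with the C4 carbanion for the amide, or the C4 carbanion may deprotonate the α-CH2 of 14 instead of adding, so that 11 is recovered. The fallback takes ring B out of the strong-base step.
- Ester 13 is reduced (iBu2AlH, CH2Cl2, −78 °C) to 2-(2-propyl-1,3-dioxolan-2-yl)acetaldehyde F1.
- The Weiler dianion of 10 (NaH, then n-BuLi, THF) adds to it at −78 °C to give methyl 5-hydroxy-4-methyl-3-oxo-6-(2-propyl-1,3-dioxolan-2-yl)hexanoate F2.
- Silylation (TBSCl, imidazole) gives methyl 5-[(tert-butyldimethylsilyl)oxy]-4-methyl-3-oxo-6-(2-propyl-1,3-dioxolan-2-yl)hexanoate F3, in which C2 is the only doubly activated position.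
- C-alkylation of its sodium enolate with bromide 9 gives methyl 2-{[2,6-bis(benzyloxy)-3-butanoyl-4-methoxy-5-methylphenyl]methyl}-5-[(tert-butyldimethylsilyl)oxy]-4-methyl-3-oxo-6-(2-propyl-1,3-dioxolan-2-yl)hexanoate F4.
- Desilylation with HF·pyridine gives methyl 2-{[2,6-bis(benzyloxy)-3-butanoyl-4-methoxy-5-methylphenyl]methyl}-5-hydroxy-4-methyl-3-oxo-6-(2-propyl-1,3-dioxolan-2-yl)hexanoate F5.
- Dess–Martin oxidation of the C5 alcohol returns to the route at 16.

The detour starts from 13, 10 and 9 and costs three more steps.

**Step 4.** Formylation may stall at the ring carbon shielded by two benzyloxy groups, and on heating the chloroiminium reagent may instead attack the enolizable ketone (chloroformylation of the butanoyl chain). The fallback sets out from 5. Bromination with N-bromosuccinimide in MeCN at the only free ring position gives 1-[4,6-bis(benzyloxy)-5-bromo-2-methoxy-3-methylphenyl]butan-1-one F6. Stille hydroxymethylation with Bu3SnCH2OH and the zerovalent palladium catalyst Pd(PPh3)4 in dioxane at 100 °C gives alcohol 8, where the route is rejoined; step 5 is then not needed.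

**Step 2.** The selectivity between the two hydroxyls ortho to the carbonyl may be incomplete: the second benzyl group may enter next to the methyl group, or a third may follow, and the position of the later methyl ether depends on this step. The fallback fixes the ether by a different logic and sets out from 1.
- Vilsmeier formylation (POCl3, DMF) gives 2,4,6-trihydroxy-3-methylbenzaldehyde F7.
- One equivalent of MeI with K2CO3 methylates its only non-chelated hydroxyl, para to the formyl group, to give 2,6-dihydroxy-4-methoxy-3-methylbenzaldehyde F8.
- C-acylation with 2 (TiCl4, CH2Cl2) at the only free position gives 3-butanoyl-2,6-dihydroxy-4-methoxy-5-methylbenzaldehyde F9.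
- Benzylation of both chelated phenols (BnBr, K2CO3, DMF, 70 °C) returns to the route at 7.

The acylation of a formyl-bearing ring is less assured than step 1, which is why this order is held in reserve.

**Step 11.** During ketal hydrolysis the liberated triketo ester may be lost by acid-catalysed cyclodehydration to a 4-pyranone or by lactonization, the more so because a β-keto ketal hydrolyses slowly and invites forcing. The fallback avoids any ketal and builds the C6–C7 bond last by polyanion chemistry, setting out from 11. Its trilithium salt (LDA, THF) is acylated at C4 with N-methoxy-N-methylacetamide to give methyl 2-{[2,6-bis(benzyloxy)-3-butanoyl-4-methoxy-5-methylphenyl]methyl}-4-methyl-3,5-dioxohexanoate F10. The polyanion of F10 (LDA, 4.1 equiv) is then acylated at its terminal methyl group with N-methoxy-N-methylbutanamide, which gives 17 and rejoins the route there.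

## Further compounds

F0 | step 12 | none | none
F1 | step 10 | 2-(2-propyl-1,3-dioxolan-2-yl)acetaldehyde | CCCC1(CC=O)OCCO1
F2 | step 10 | methyl 5-hydroxy-4-methyl-3-oxo-6-(2-propyl-1,3-dioxolan-2-yl)hexanoate (diastereomer mixture) | CCCC1(CC(O)C(C)C(=O)CC(=O)OC)OCCO1
F3 | step 10 | methyl 5-[(tert-butyldimethylsilyl)oxy]-4-methyl-3-oxo-6-(2-propyl-1,3-dioxolan-2-yl)hexanoate (diastereomer mixture) | CCCC1(CC(O[Si](C)(C)C(C)(C)C)C(C)C(=O)CC(=O)OC)OCCO1
F4 | step 10 | methyl 2-{[2,6-bis(benzyloxy)-3-butanoyl-4-methoxy-5-methylphenyl]methyl}-5-[(tert-butyldimethylsilyl)oxy]-4-methyl-3-oxo-6-(2-propyl-1,3-dioxolan-2-yl)hexanoate (diastereomer mixture) | CCCC1(CC(O[Si](C)(C)C(C)(C)C)C(C)C(=O)C(Cc2c(OCc3ccccc3)c(C)c(OC)c(C(=O)CCC)c2OCc2ccccc2)C(=O)OC)OCCO1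
F5 | step 10 | methyl 2-{[2,6-bis(benzyloxy)-3-butanoyl-4-methoxy-5-methylphenyl]methyl}-5-hydroxy-4-methyl-3-oxo-6-(2-propyl-1,3-dioxolan-2-yl)hexanoate (diastereomer mixture) | CCCC1(CC(O)C(C)C(=O)C(Cc2c(OCc3ccccc3)c(C)c(OC)c(C(=O)CCC)c2OCc2ccccc2)C(=O)OC)OCCO1
F6 | step 4 | 1-[4,6-bis(benzyloxy)-5-bromo-2-methoxy-3-methylphenyl]butan-1-one | CCCC(=O)c1c(OC)c(C)c(OCc2ccccc2)c(Br)c1OCc1ccccc1
F7 | step 2 | 2,4,6-trihydroxy-3-methylbenzaldehyde | Cc1c(O)cc(O)c(C=O)c1O
F8 | step 2 | 2,6-dihydroxy-4-methoxy-3-methylbenzaldehyde | COc1cc(O)c(C=O)c(O)c1C
F9 | step 2 | 3-butanoyl-2,6-dihydroxy-4-methoxy-5-methylbenzaldehyde | CCCC(=O)c1c(OC)c(C)c(O)c(C=O)c1O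
F10 | step 11 | methyl 2-{[2,6-bis(benzyloxy)-3-butanoyl-4-methoxy-5-methylphenyl]methyl}-4-methyl-3,5-dioxohexanoate (configuration unassigned) | CC(=O)C(C)C(=O)C(Cc1c(OCc2ccccc2)c(C)c(OC)c(C(=O)CCC)c1OCc1ccccc1)C(=O)OC
A1 | alternative 1 | 2-{[2,6-bis(butanoyloxy)-4-methoxy-3-methylphenyl]methyl}-4-methylbenzene-1,3,5-triyl tributanoate | c1c(OC(=O)CCC)c(C)c(OC(=O)CCC)c(Cc2c(OC(=O)CCC)c(C)c(OC)cc2OC(=O)CCC)c1OC(=O)CCC
A2 | alternative 1 | tributanoate of the target (one positional isomer: esters at A4, A6 and B2) | CCCC(=O)c1c(O)c(C)c(OC(=O)CCC)c(Cc2c(OC(=O)CCC)c(C)c(OC)c(C(=O)CCC)c2O)c1OC(=O)CCC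
A3 | alternative 2 | 6-{2-[2,4,6-tris(benzyloxy)-3-butanoyl-5-methylphenyl]ethyl}-4-methoxy-5-methyl-2H-pyran-2-one | COC1=CC(=O)OC(CCc2c(OCc3ccccc3)c(C)c(OCc3ccccc3)c(C(=O)CCC)c2OCc2ccccc2)=C1C
A4 | alternative 2 | 1-{2,4,6-tris(benzyloxy)-3-[(2,6-dihydroxy-4-methoxy-3-methylphenyl)methyl]-5-methylphenyl}butan-1-one | CCCC(=O)c1c(OCc2ccccc2)c(C)c(OCc2ccccc2)c(Cc2c(O)c(C)c(OC)cc2O)c1OCc1ccccc1
A5 | alternative 3 | 3-(benzyloxy)-4-{[2,4,6-tris(benzyloxy)-3-butanoyl-5-methylphenyl]methyl}cyclobut-2-en-1-one (racemic) | O=C1C=C(OCc2ccccc2)C1Cc1c(OCc2ccccc2)c(C)c(OCc2ccccc2)c(C(=O)CCC)c1OCc1ccccc1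
A6 | alternative 3 | 1-methoxyprop-1-yne | CC#COC
A7 | alternative 3 | 1-{2,4,6-tris(benzyloxy)-3-{[2-(benzyloxy)-6-hydroxy-4-methoxy-5-methylphenyl]methyl}-5-methylphenyl}butan-1-one | CCCC(=O)c1c(OCc2ccccc2)c(C)c(OCc2ccccc2)c(Cc2c(O)c(C)c(OC)cc2OCc2ccccc2)c1OCc1ccccc1
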